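**Retrosynthetic overview**
- Target ⇐ chelation-controlled 5-O-demethylation and hydrogenolysis of a 7,2'-di-O-benzyl-5-O-methyl flavone; rings A and B are bought as benzenes, ring C is the only ring formed and it is formed last.
- Ring C ⇐ oxidative cyclisation of a 2'-hydroxychalcone; the chalcone C=C ⇐ intermolecular Claisen–Schmidt aldol condensation of a ring A acetophenone with a ring B benzaldehyde (key C–C bond).
- Ring A ketone ⇐ Hoesch acylation of symmetric 2,5-dimethoxyresorcinol (only one possible site, so the 5,7,8-oxygenation pattern is unambiguous), then selective 4-O-benzylation.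
- 2,5-Dimethoxyresorcinol ⇐ 5-methoxyresorcinol via bis-MOM ether, ortho-lithiation/borylation/oxidation between the two OMOM groups, O-methylation, MOM removal.
- Ring B aldehyde ⇐ 2,4,5-trimethoxybenzaldehyde by ortho-demethylation and O-benzylation.

Assumption: the target has no stereocentre and is achiral, so no asymmetric step is needed; the only stereo-element on the way is the E-alkene of the chalcone, which disappears on cyclisation.

**Route**

Step 1
Reactants: 1 5-methoxybenzene-1,3-diol (5-methoxyresorcinol)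
Product: 2 1-methoxy-3,5-bis(methoxymethoxy)benzene
Conditions: NaH (2.4 equiv), MOMCl (2.4 equiv), DMF, 0 °C → rt
Reagents that add atoms: chloromethyl methyl ether (MOMCl), COCCl
Why: Williamson-type O-alkylation of both sodium phenoxides by the reactive α-chloro ether gives the bis-MOM ether, which is the directing group for the next step.

Step 2
Reactants: 2 1-methoxy-3,5-bis(methoxymethoxy)benzene
Product: 5 4-methoxy-2,6-bis(methoxymethoxy)phenol, via aryllithium 3 (not isolated), via dimethyl arylboronate 4 (not isolated)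
Conditions: n-BuLi (1.15 equiv), THF, 0 °C, 1 h; B(OMe)3 (1.5 equiv), −78 °C → rt; AcOH, 30% H2O2, 0 °C → rt
Reagents that add atoms: hydrogen peroxide, OO
Why: Directed ortho-metalation takes place at the carbon flanked by the two chelating OMOM groups (stronger directors than OMe), and borylation followed by peroxide oxidation (1,2-aryl shift from boron to oxygen) turns the C–Li bond into C–OH.

Step 3
Reactants: 5 4-methoxy-2,6-bis(methoxymethoxy)phenol
Product: 6 2,5-dimethoxy-1,3-bis(methoxymethoxy)benzene
Conditions: MeI (1.5 equiv), K2CO3 (2 equiv), DMF, rt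
Reagents that add atoms: iodomethane, CI
Why: Williamson ether synthesis on the only free phenol installs the methyl ether that becomes the 8-OMe of the flavone.

Step 4
Reactants: 6 2,5-dimethoxy-1,3-bis(methoxymethoxy)benzene
Product: 7 2,5-dimethoxybenzene-1,3-diol
Conditions: conc. HCl (cat.), MeOH, 50 °C
Reagents that add atoms: none
Why: Acid-catalysed acetal exchange transfers both MOM groups to methanol as dimethoxymethane while the aryl methyl ethers are inert.

Step 5
Reactants: 7 2,5-dimethoxybenzene-1,3-diol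
Product: 9 1-(2,4-dihydroxy-3,6-dimethoxyphenyl)ethan-1-one, via ketiminium chloride 8 (not isolated)
Conditions: MeCN (1.5 equiv), ZnCl2, HCl (g), Et2O, 0 °C; then H2O, reflux
Reagents that add atoms: acetonitrile, CC#N; water, O
Why: Houben–Hoesch acylation of the electron-rich resorcinol occurs at C4, which is equivalent to C6 by symmetry, so a single regioisomer forms, and the ketiminium salt is hydrolysed to the methyl ketone.

Step 6
Reactants: 9 1-(2,4-dihydroxy-3,6-dimethoxyphenyl)ethan-1-one
Product: 10 1-[4-(benzyloxy)-2-hydroxy-3,6-dimethoxyphenyl]ethan-1-one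
Conditions: BnBr (1.05 equiv), K2CO3 (1.2 equiv), acetone, reflux
Reagents that add atoms: benzyl bromide, BrCc1ccccc1
Why: Williamson benzylation is selective for the 4-OH because the 2-OH is deactivated by its hydrogen bond to the ketone, so the phenol that later becomes the ring oxygen stays free.

Step 7
Reactants: 11 2,4,5-trimethoxybenzaldehyde
Product: 12 2-hydroxy-4,5-dimethoxybenzaldehyde
Conditions: BCl3 (1.2 equiv, 1 M in CH2Cl2), CH2Cl2, 0 °C → rt; then H2O
Reagents that add atoms: none
Why: Chelation-controlled Lewis-acid demethylation, in which BCl3 bridges the aldehyde oxygen and the ortho methoxy group, cleaves only the 2-OMe.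

Step 8
Reactants: 12 2-hydroxy-4,5-dimethoxybenzaldehyde
Product: 13 2-(benzyloxy)-4,5-dimethoxybenzaldehyde
Conditions: BnBr (1.2 equiv), K2CO3 (1.5 equiv), DMF, 60 °C
Reagents that add atoms: benzyl bromide, BrCc1ccccc1
Why: Williamson benzylation masks the salicylaldehyde phenol so that the aldehyde stays electrophilic in the base-mediated condensation.

Step 9
Reactants: 10 1-[4-(benzyloxy)-2-hydroxy-3,6-dimethoxyphenyl]ethan-1-one; 13 2-(benzyloxy)-4,5-dimethoxybenzaldehyde
Product: 15 (E)-1-[4-(benzyloxy)-2-hydroxy-3,6-dimethoxyphenyl]-3-[2-(benzyloxy)-4,5-dimethoxyphenyl]prop-2-en-1-one, via racemic aldol adduct 14 (not isolated)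
Conditions: KOH (50% aq, 10 equiv), EtOH, rt, 24–48 h; then 1 M HCl, 0 °C
Reagents that add atoms: none
Why: Claisen–Schmidt crossed aldol condensation, in which the methyl ketone enolate adds to the non-enolisable aldehyde and the adduct dehydrates to the conjugated enone, with the E geometry set thermodynamically.

Step 10
Reactants: 15 (E)-1-[4-(benzyloxy)-2-hydroxy-3,6-dimethoxyphenyl]-3-[2-(benzyloxy)-4,5-dimethoxyphenyl]prop-2-en-1-one
Product: 17 7-(benzyloxy)-2-[2-(benzyloxy)-4,5-dimethoxyphenyl]-5,8-dimethoxy-4H-chromen-4-one, via racemic flavanone 16 (not isolated)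
Conditions: I2 (0.1 equiv), DMSO, 130 °C, 1–2 h; then aq Na2S2O3
Reagents that add atoms: none
Why: Iodine-catalysed oxidative cyclisation (oxa-Michael closure of the 2'-phenol to the flavanone, then iodine-mediated dehydrogenation with DMSO as terminal oxidant) forms ring C, and the transient flavanone stereocentre is destroyed.

Step 11
Reactants: 17 7-(benzyloxy)-2-[2-(benzyloxy)-4,5-dimethoxyphenyl]-5,8-dimethoxy-4H-chromen-4-one
Product: 18 7-hydroxy-2-(2-hydroxy-4,5-dimethoxyphenyl)-5,8-dimethoxy-4H-chromen-4-one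
Conditions: H2 (1 atm), 10% Pd/C, THF/MeOH, rt
Reagents that add atoms: none
Why: Catalytic hydrogenolysis cleaves both aryl benzyl ethers under conditions that leave the methyl ethers and the conjugated chromone double bond untouched if the reaction is stopped at full debenzylation.

Step 12
Reactants: 18 7-hydroxy-2-(2-hydroxy-4,5-dimethoxyphenyl)-5,8-dimethoxy-4H-chromen-4-one
Product: 19 5,7-dihydroxy-2-(2-hydroxy-4,5-dimethoxyphenyl)-8-methoxy-4H-chromen-4-one
Conditions: BCl3 (4 equiv, 1 M in CH2Cl2), CH2Cl2, −78 → 0 °C; then MeOH, H2O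
Reagents that add atoms: none
Why: Chelation-controlled Lewis-acid demethylation, in which BCl3 binds the C4 carbonyl and the peri 5-methoxy oxygen in a six-membered chelate, cleaves only that methyl and leaves the 8-, 4'- and 5'-methyl ethers.

**Compound list**
1 | 5-methoxybenzene-1,3-diol (5-methoxyresorcinol) | COc1cc(O)cc(O)c1 | starting material
2 | 1-methoxy-3,5-bis(methoxymethoxy)benzene | COCOc1cc(OC)cc(OCOC)c1 | intermediate
3 | [4-methoxy-2,6-bis(methoxymethoxy)phenyl]lithium (aryllithium) | [Li]c1c(OCOC)cc(OC)cc1OCOC | intermediate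
4 | dimethyl [4-methoxy-2,6-bis(methoxymethoxy)phenyl]boronate | COB(OC)c1c(OCOC)cc(OC)cc1OCOC | intermediate
5 | 4-methoxy-2,6-bis(methoxymethoxy)phenol | COCOc1cc(OC)cc(OCOC)c1O | intermediate
6 | 2,5-dimethoxy-1,3-bis(methoxymethoxy)benzene | COCOc1cc(OC)cc(OCOC)c1OC | intermediate
7 | 2,5-dimethoxybenzene-1,3-diol | COc1cc(O)c(OC)c(O)c1 | intermediate
8 | 1-(2,4-dihydroxy-3,6-dimethoxyphenyl)ethan-1-iminium chloride (ketiminium chloride) | CC(=[NH2+])c1c(OC)cc(O)c(OC)c1O.[Cl-] | intermediate
9 | 1-(2,4-dihydroxy-3,6-dimethoxyphenyl)ethan-1-one | CC(=O)c1c(OC)cc(O)c(OC)c1O | intermediate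
10 | 1-[4-(benzyloxy)-2-hydroxy-3,6-dimethoxyphenyl]ethan-1-one | CC(=O)c1c(OC)cc(OCc2ccccc2)c(OC)c1O | intermediate
11 | 2,4,5-trimethoxybenzaldehyde | COc1cc(OC)c(C=O)cc1OC | starting material
12 | 2-hydroxy-4,5-dimethoxybenzaldehyde | COc1cc(O)c(C=O)cc1OC | intermediate
13 | 2-(benzyloxy)-4,5-dimethoxybenzaldehyde | COc1cc(OCc2ccccc2)c(C=O)cc1OC | intermediate
14 | racemic 1-[4-(benzyloxy)-2-hydroxy-3,6-dimethoxyphenyl]-3-[2-(benzyloxy)-4,5-dimethoxyphenyl]-3-hydroxypropan-1-one (aldol adduct) | COc1cc(OCc2ccccc2)c(C(O)CC(=O)c2c(OC)cc(OCc3ccccc3)c(OC)c2O)cc1OC | intermediate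
15 | (E)-1-[4-(benzyloxy)-2-hydroxy-3,6-dimethoxyphenyl]-3-[2-(benzyloxy)-4,5-dimethoxyphenyl]prop-2-en-1-one (chalcone) | COc1cc(OCc2ccccc2)c(/C=C/C(=O)c2c(OC)cc(OCc3ccccc3)c(OC)c2O)cc1OC | intermediate
16 | racemic 7-(benzyloxy)-2-[2-(benzyloxy)-4,5-dimethoxyphenyl]-5,8-dimethoxy-2,3-dihydro-4H-chromen-4-one (flavanone) | COc1cc(OCc2ccccc2)c(C2CC(=O)c3c(OC)cc(OCc4ccccc4)c(OC)c3O2)cc1OC | intermediate
17 | 7-(benzyloxy)-2-[2-(benzyloxy)-4,5-dimethoxyphenyl]-5,8-dimethoxy-4H-chromen-4-one | COc1cc(OCc2ccccc2)c(-c2cc(=O)c3c(OC)cc(OCc4ccccc4)c(OC)c3o2)cc1OC | intermediate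
18 | 7-hydroxy-2-(2-hydroxy-4,5-dimethoxyphenyl)-5,8-dimethoxy-4H-chromen-4-one | COc1cc(O)c(-c2cc(=O)c3c(OC)cc(O)c(OC)c3o2)cc1OC | intermediate
19 | 5,7-dihydroxy-2-(2-hydroxy-4,5-dimethoxyphenyl)-8-methoxy-4H-chromen-4-one (achiral) | COc1cc(O)c(-c2cc(=O)c3c(O)cc(O)c(OC)c3o2)cc1OC | target

**Summary**
Total step count: 12. Longest linear sequence: 10 steps (steps 1–6, then 9–12); steps 7–8 form the convergent ring B branch.

Steps most likely to fail:

Step 2 (lithiation/borylation/oxidation; risk of over-oxidation of the very electron-rich phenol or a poor boronate yield). The fallback sets out from 2 and comes back at 5. Compound 2 is lithiated as before, but the aryllithium is trapped with DMF to give 4-methoxy-2,6-bis(methoxymethoxy)benzaldehyde F1, a stable aldehyde that can be freed of any regioisomer by crystallisation. Baeyer–Villiger (Dakin-type) oxidation with mCPBA in NaHCO3-buffered CH2Cl2 gives 4-methoxy-2,6-bis(methoxymethoxy)phenyl formate F2, and K2CO3/MeOH methanolysis releases phenol 5. The oxygen is thus installed by carbonyl-to-oxygen aryl migration, not through a boronate.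

Step 10 (I2/DMSO; risk of partial benzyl or 5-O-methyl cleavage by HI, or ring iodination). The fallback sets out from 15 and comes back at 17. The chalcone is cyclised under mild base (NaOAc, EtOH, reflux) and flavanone 16 is isolated this time. It is then dehydrogenated by hydride abstraction with DDQ in dioxane at reflux to give flavone 17. No iodine or HI is involved and no compound outside the list is made (F0).

Step 12 (BCl3 on the free bis-phenol; risk of additional loss of the 8-methyl group next to the 7-OH, or poor solubility). The fallback sets out from 17 and comes back at 19, with the order of deprotection reversed. The 5-methyl ether is cleaved first on the fully benzylated flavone with MgI2·OEt2 (toluene/Et2O, 80 °C), which attacks only the ether peri to the carbonyl and gives 7-(benzyloxy)-2-[2-(benzyloxy)-4,5-dimethoxyphenyl]-5-hydroxy-8-methoxy-4H-chromen-4-one F3. Hydrogenolysis (H2, 10% Pd/C, THF/MeOH) then removes both benzyl groups to give 19, so no Lewis acid ever meets the free 7-OH/8-OMe pair.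

**Further compounds**
F1 | step 2 | 4-methoxy-2,6-bis(methoxymethoxy)benzaldehyde | COCOc1cc(OC)cc(OCOC)c1C=O
F2 | step 2 | 4-methoxy-2,6-bis(methoxymethoxy)phenyl formate | COCOc1cc(OC)cc(OCOC)c1OC=O
F0 | step 10 | none | none
F3 | step 12 | 7-(benzyloxy)-2-[2-(benzyloxy)-4,5-dimethoxyphenyl]-5-hydroxy-8-methoxy-4H-chromen-4-one | COc1cc(OCc2ccccc2)c(-c2cc(=O)c3c(O)cc(OCc4ccccc4)c(OC)c3o2)cc1OC
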